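**Strategy.** The oxolane O1–C2 bond is disconnected last. Ring B carries the only free phenol, para to the benzylic C2 methylene, so a flavin-dependent 4-alkylphenol oxidase can dehydrogenate that one CH2 to a p-quinone methide. The C5 primary hydroxyl captures it (5-exo), closing the oxolane and setting C2 trans to the C3 hydroxymethyl. The precursor is the biaryl seco-triol 22: a 2,3-dibenzylbutane-1,2,4-triol arm on ring B, the finished tetralin on ring C, and rings A, C and D as benzyl ethers. Both arms come from one bromophenol dioxolanone (malate alkylation, then self-regenerating alkylation), and a Suzuki coupling joins them.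

Key step: step 17

Labels: ring A = the 3-oxy-4-methoxybenzyl ring on oxolane C4; ring B = the aryl ring on oxolane C2; ring C = its biaryl partner, bonded to tetralin C1; ring D = the benzo ring of the tetralin. Oxolane atoms: O1, C2 (aryl), C3 (CH2OH), C4 (OH, benzyl), C5.

Design note: in 22 ring A is a benzyl ether as well, so ring B holds the only phenol of the precursor and one hydrogenolysis at the end frees all three masked phenols.

Assumption: diester 5 and the O-benzylated benzyl alcohols 9 and 13 are purchased; the ring B–ring C axis has one ortho substituent on each side and is taken to rotate freely, so no axial isomers are counted.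

Step 1
Reactants: 1 5-bromovanillin
Product: 2 3-bromo-4-(tert-butyldimethylsilyloxy)-5-methoxybenzaldehyde
Conditions: TBSCl, imidazole, DMF, rt
Reagents that add atoms: tert-butyldimethylsilyl chloride, CC(C)(C)[Si](C)(C)Cl
Why: Imidazole-promoted O-silylation masks the acidic phenol so that a benzylic bromide can be made and used in an enolate alkylation.

Step 2
Reactants: 2 3-bromo-4-(tert-butyldimethylsilyloxy)-5-methoxybenzaldehyde
Product: 3 [3-bromo-4-(tert-butyldimethylsilyloxy)-5-methoxyphenyl]methanol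
Conditions: NaBH4, THF/EtOH, 0 °C
Reagents that add atoms: none
Why: Borohydride reduction of the aryl aldehyde is fast at 0 °C and should leave the aryl bromide and the flanked aryl silyl ether untouched.

Step 3
Reactants: 3 [3-bromo-4-(tert-butyldimethylsilyloxy)-5-methoxyphenyl]methanol
Product: 4 3-bromo-4-(tert-butyldimethylsilyloxy)-5-methoxybenzyl bromide
Conditions: CBr4, PPh3, CH2Cl2, 0 °C
Reagents that add atoms: tetrabromomethane, BrC(Br)(Br)Br
Why: Appel bromination converts the primary benzylic alcohol into the bromide under neutral conditions that the silyl ether tolerates.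

Step 4
Reactants: 5 diethyl (S)-malate; 4 3-bromo-4-(tert-butyldimethylsilyloxy)-5-methoxybenzyl bromide
Product: 6 diethyl (2S,3R)-3-[[3-bromo-4-(tert-butyldimethylsilyloxy)-5-methoxyphenyl]methyl]-2-hydroxybutanedioate
Conditions: LiHMDS (2.2 equiv), THF, −78 to −20 °C; then 4, −78 to −10 °C; AcOH quench
Reagents that add atoms: none
Why: Fráter–Seebach alkylation: the chelated lithium alkoxide–enolate of 5 should be alkylated by the benzylic bromide on the face anti to the C2 oxygen, setting C3 as R (2,3-anti), with the minor syn isomer removed by chromatography.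

Step 5
Reactants: 6 diethyl (2S,3R)-3-[[3-bromo-4-(tert-butyldimethylsilyloxy)-5-methoxyphenyl]methyl]-2-hydroxybutanedioate
Product: 7 (2S,3R)-3-[(3-bromo-4-hydroxy-5-methoxyphenyl)methyl]-2-hydroxybutanedioic acid
Conditions: KOH, EtOH/H2O, rt to 50 °C; then aq HCl
Reagents that add atoms: potassium hydroxide, [K+].[OH-]
Why: Saponification of both ethyl esters also cleaves the base-labile aryl silyl ether, so one operation should give the phenolic diacid, whose carboxylate form resists epimerisation at C3.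

Step 6
Reactants: 7 (2S,3R)-3-[(3-bromo-4-hydroxy-5-methoxyphenyl)methyl]-2-hydroxybutanedioic acid
Product: 8 (2R)-3-(3-bromo-4-hydroxy-5-methoxyphenyl)-2-[(2S,4S)-2-tert-butyl-5-oxo-1,3-dioxolan-4-yl]propanoic acid (tert-butyl cis to the side chain)
Conditions: tBuCHO, TsOH·H2O (cat.), H2SO4 (cat.), pentane/CH2Cl2, reflux, Dean–Stark
Reagents that add atoms: pivalaldehyde, CC(C)(C)C=O
Why: Seebach acetalisation of the α-hydroxy acid: the five-membered dioxolanone is favoured over the six-membered ring from the β-carboxyl, and the equilibrating acid conditions should set the acetal carbon cis to the side chain (2S), the isomer purified by crystallisation.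

Step 7
Reactants: 9 3-benzyloxy-4-methoxybenzyl alcohol
Product: 10 3-benzyloxy-4-methoxybenzyl bromide
Conditions: PBr3, Et2O, 0 °C
Reagents that add atoms: phosphorus tribromide, BrP(Br)Br
Why: PBr3 converts the electron-rich benzylic alcohol into the bromide through the phosphite ester (SN2); the bromide is used at once.

Step 8
Reactants: 8 (2R)-3-(3-bromo-4-hydroxy-5-methoxyphenyl)-2-[(2S,4S)-2-tert-butyl-5-oxo-1,3-dioxolan-4-yl]propanoic acid; 10 3-benzyloxy-4-methoxybenzyl bromide
Product: 11 (2R)-2-[(2S,4S)-4-[(3-benzyloxy-4-methoxyphenyl)methyl]-2-tert-butyl-5-oxo-1,3-dioxolan-4-yl]-3-(3-bromo-4-hydroxy-5-methoxyphenyl)propanoic acid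
Conditions: LiHMDS (3.3 equiv), THF/DMPU, −78 °C; then 10, −78 °C; AcOH quench
Reagents that add atoms: none
Why: Seebach self-regeneration of stereocentres: the trilithio species (phenoxide, carboxylate, dioxolanone enolate) should be C-alkylated on the face opposite the tert-butyl group, so the benzyl group replaces H at the carbinol carbon with retention (4S), while the carboxylate keeps the side-chain α-position from enolising and the flanked lithium phenoxide stays inert at −78 °C.

Step 9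
Reactants: 11 (2R)-2-[(2S,4S)-4-[(3-benzyloxy-4-methoxyphenyl)methyl]-2-tert-butyl-5-oxo-1,3-dioxolan-4-yl]-3-(3-bromo-4-hydroxy-5-methoxyphenyl)propanoic acid
Product: 12 (2S,3S)-2-[(3-benzyloxy-4-methoxyphenyl)methyl]-3-[(3-bromo-4-hydroxy-5-methoxyphenyl)methyl]butane-1,2,4-triol
Conditions: LiAlH4, THF, 0 °C to rt; Rochelle salt work-up
Reagents that add atoms: none
Why: Hydride reduction turns the dioxolanone carbonyl and the carboxylate into the two primary alcohols and frees the tertiary hydroxyl with loss of the pivalaldehyde unit, and the aryl bromide should survive at or below room temperature.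

Step 10
Reactants: 13 4-benzyloxy-3-methoxybenzyl alcohol
Product: 14 4-benzyloxy-3-methoxybenzyl bromide
Conditions: PBr3, Et2O, 0 °C
Reagents that add atoms: phosphorus tribromide, BrP(Br)Br
Why: The same SN2 bromination through the phosphite ester as in step 7; the bromide is used at once.

Step 11
Reactants: 8 (2R)-3-(3-bromo-4-hydroxy-5-methoxyphenyl)-2-[(2S,4S)-2-tert-butyl-5-oxo-1,3-dioxolan-4-yl]propanoic acid; 14 4-benzyloxy-3-methoxybenzyl bromide
Product: 15 (2R)-2-[(2S,4S)-4-[(4-benzyloxy-3-methoxyphenyl)methyl]-2-tert-butyl-5-oxo-1,3-dioxolan-4-yl]-3-(3-bromo-4-hydroxy-5-methoxyphenyl)propanoic acid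
Conditions: LiHMDS (3.3 equiv), THF/DMPU, −78 °C; then 14, −78 °C; AcOH quench
Reagents that add atoms: none
Why: The same self-regenerating dioxolanone enolate alkylation as in step 8, with attack anti to the tert-butyl group fixing the quaternary carbinol carbon (4S) with retention.

Step 12
Reactants: 15 (2R)-2-[(2S,4S)-4-[(4-benzyloxy-3-methoxyphenyl)methyl]-2-tert-butyl-5-oxo-1,3-dioxolan-4-yl]-3-(3-bromo-4-hydroxy-5-methoxyphenyl)propanoic acid
Product: 16 (2S,3S)-2-[(4-benzyloxy-3-methoxyphenyl)methyl]-3-[(3-bromo-4-hydroxy-5-methoxyphenyl)methyl]butane-1,2,4-triol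
Conditions: LiAlH4, THF, 0 °C to rt; Rochelle salt work-up
Reagents that add atoms: none
Why: The same hydride reduction of dioxolanone and carboxylate as in step 9 should give the triol without touching either stereocentre.

Step 13
Reactants: 16 (2S,3S)-2-[(4-benzyloxy-3-methoxyphenyl)methyl]-3-[(3-bromo-4-hydroxy-5-methoxyphenyl)methyl]butane-1,2,4-triol
Product: 19 (2S,3S,4S)-6-benzyloxy-4-(3-bromo-4-hydroxy-5-methoxyphenyl)-2,3-bis(hydroxymethyl)-7-methoxy-1,2,3,4-tetrahydronaphthalen-2-ol, via quinone methide 17 (not isolated), via oxolane 18 (not isolated)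
Conditions: DDQ (1.05 equiv), CH2Cl2/1,4-dioxane, 0 °C; then TFA, 0 °C to rt; aq NaHCO3
Reagents that add atoms: none
Why: DDQ dehydrogenation of the only free 4-alkylphenol gives quinone methide 17, which the C1 hydroxyl traps as oxolane 18; acid then reopens this benzylic ether to the p-hydroxybenzyl cation, and intramolecular Friedel–Crafts attack by ring D para to its methoxy group should close the tetralin irreversibly with the aryl group trans to the neighbouring hydroxymethyl (4S).

Step 14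
Reactants: 19 (2S,3S,4S)-6-benzyloxy-4-(3-bromo-4-hydroxy-5-methoxyphenyl)-2,3-bis(hydroxymethyl)-7-methoxy-1,2,3,4-tetrahydronaphthalen-2-ol
Product: 20 (2S,3S,4S)-6-benzyloxy-4-(4-benzyloxy-3-bromo-5-methoxyphenyl)-2,3-bis(hydroxymethyl)-7-methoxy-1,2,3,4-tetrahydronaphthalen-2-ol
Conditions: BnBr, K2CO3, DMF, rt
Reagents that add atoms: benzyl bromide, BrCc1ccccc1
Why: Williamson etherification: carbonate ionises only the phenol, so ring C oxygen should be benzylated selectively in the presence of the three aliphatic hydroxyls.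

Step 15
Reactants: 20 (2S,3S,4S)-6-benzyloxy-4-(4-benzyloxy-3-bromo-5-methoxyphenyl)-2,3-bis(hydroxymethyl)-7-methoxy-1,2,3,4-tetrahydronaphthalen-2-ol
Product: 21 (2S,3S,4S)-6-benzyloxy-4-[4-benzyloxy-3-methoxy-5-(4,4,5,5-tetramethyl-1,3,2-dioxaborolan-2-yl)phenyl]-2,3-bis(hydroxymethyl)-7-methoxy-1,2,3,4-tetrahydronaphthalen-2-ol
Conditions: B2pin2, PdCl2(dppf), KOAc, 1,4-dioxane, 85 °C
Reagents that add atoms: bis(pinacolato)diboron, CC1(C)OB(OC1(C)C)B1OC(C)(C)C(C)(C)O1
Why: Miyaura borylation of the aryl bromide; the weak acetate base suppresses biaryl homocoupling and free hydroxyls are tolerated.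

Step 16
Reactants: 21 (2S,3S,4S)-6-benzyloxy-4-[4-benzyloxy-3-methoxy-5-(4,4,5,5-tetramethyl-1,3,2-dioxaborolan-2-yl)phenyl]-2,3-bis(hydroxymethyl)-7-methoxy-1,2,3,4-tetrahydronaphthalen-2-ol; 12 (2S,3S)-2-[(3-benzyloxy-4-methoxyphenyl)methyl]-3-[(3-bromo-4-hydroxy-5-methoxyphenyl)methyl]butane-1,2,4-triol
Product: 22 (2S,3S)-2-[(3-benzyloxy-4-methoxyphenyl)methyl]-3-[[2'-benzyloxy-5'-[(1S,2S,3S)-7-benzyloxy-3-hydroxy-2,3-bis(hydroxymethyl)-6-methoxy-1,2,3,4-tetrahydronaphthalen-1-yl]-6-hydroxy-3',5-dimethoxybiphenyl-3-yl]methyl]butane-1,2,4-triol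
Conditions: Pd(OAc)2, SPhos, K3PO4, 1,4-dioxane/H2O, 80 °C
Reagents that add atoms: none
Why: Suzuki–Miyaura cross-coupling joins ring B to ring C between two partners with one ortho substituent each; the electron-rich SPhos ligand should drive oxidative addition into the bromophenoxide, and the free hydroxyls are tolerated.

Step 17
Reactants: 22 (2S,3S)-2-[(3-benzyloxy-4-methoxyphenyl)methyl]-3-[[2'-benzyloxy-5'-[(1S,2S,3S)-7-benzyloxy-3-hydroxy-2,3-bis(hydroxymethyl)-6-methoxy-1,2,3,4-tetrahydronaphthalen-1-yl]-6-hydroxy-3',5-dimethoxybiphenyl-3-yl]methyl]butane-1,2,4-triol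
Product: 24 (3S,4R,5S)-3-[(3-benzyloxy-4-methoxyphenyl)methyl]-5-[2'-benzyloxy-5'-[(1S,2S,3S)-7-benzyloxy-3-hydroxy-2,3-bis(hydroxymethyl)-6-methoxy-1,2,3,4-tetrahydronaphthalen-1-yl]-6-hydroxy-3',5-dimethoxybiphenyl-3-yl]-4-(hydroxymethyl)oxolan-3-ol, via quinone methide 23 (not isolated)
Conditions: eugenol oxidase variant (flavoprotein 4-alkylphenol oxidase with a substrate channel widened by directed evolution), air, catalase, 50 mM potassium phosphate pH 8.0, 15% v/v DMSO, 30 °C
Reagents that add atoms: none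
Why: Proposed new method: the flavoprotein should bind 22 through its single phenolate (ring B), transfer hydride from the para benzylic CH2 to the covalently bound flavin to give p-quinone methide 23 and be reoxidised by O2, after which the primary hydroxyl on C5 adds to the methide carbon and rearomatises ring B, forming O1–C2. The closest known reactions are the oxidase-mediated hydroxylations of 4-alkylphenols, in which water captures the same enzyme-bound quinone methide, and the chemical quinone-methide etherification rehearsed in step 13; new are the bulky biaryl substrate, for which a variant with a widened substrate channel has to be evolved, and an internal alcohol as the trap. The oxolane closes in a 5-exo-trig mode, the only low-strain option because the C4 tertiary hydroxyl and the C3 hydroxymethyl could only form oxetanes. C2 is controlled by the adjacent C3 stereocentre: in the envelope-like transition state ring B and the C3 hydroxymethyl lie pseudo-equatorial on opposite faces, which should give the 2,3-trans (2S) isomer whether the ring closes in the active site or after release of 23. The step needs site selectivity over the other benzylic C–H positions and chemoselectivity over hydration of 23 or its tautomerisation to a styrene; the first is secured because rings A, C and D are benzyl ethers that can form neither a phenolate nor a quinone methide, the second by the proximity of the C5 hydroxyl, which should make ring closure faster than bimolecular capture.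

Step 18
Reactants: 24 (3S,4R,5S)-3-[(3-benzyloxy-4-methoxyphenyl)methyl]-5-[2'-benzyloxy-5'-[(1S,2S,3S)-7-benzyloxy-3-hydroxy-2,3-bis(hydroxymethyl)-6-methoxy-1,2,3,4-tetrahydronaphthalen-1-yl]-6-hydroxy-3',5-dimethoxybiphenyl-3-yl]-4-(hydroxymethyl)oxolan-3-ol
Product: 25 (3S,4R,5S)-5-[2',6-dihydroxy-5'-[(1S,2S,3S)-3,7-dihydroxy-2,3-bis(hydroxymethyl)-6-methoxy-1,2,3,4-tetrahydronaphthalen-1-yl]-3',5-dimethoxybiphenyl-3-yl]-3-[(3-hydroxy-4-methoxyphenyl)methyl]-4-(hydroxymethyl)oxolan-3-ol (CNP0252244.1)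
Conditions: H2 (1 atm), Pd/C, EtOAc/EtOH, rt, stopped at full debenzylation
Reagents that add atoms: none
Why: Hydrogenolysis of the three aryl benzyl ethers is much faster than cleavage of the benzylic oxolane C2–O1 bond in a neutral solvent, so the target should be released with all six stereocentres untouched.

**Compound list**

1 | 5-bromovanillin (3-bromo-4-hydroxy-5-methoxybenzaldehyde) | COc1cc(C=O)cc(Br)c1O | starting material
2 | 3-bromo-4-(tert-butyldimethylsilyloxy)-5-methoxybenzaldehyde | COc1cc(C=O)cc(Br)c1O[Si](C)(C)C(C)(C)C | intermediate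
3 | [3-bromo-4-(tert-butyldimethylsilyloxy)-5-methoxyphenyl]methanol | COc1cc(CO)cc(Br)c1O[Si](C)(C)C(C)(C)C | intermediate
4 | 3-bromo-4-(tert-butyldimethylsilyloxy)-5-methoxybenzyl bromide | COc1cc(CBr)cc(Br)c1O[Si](C)(C)C(C)(C)C | intermediate
5 | diethyl (S)-malate | CCOC(=O)C[C@H](O)C(=O)OCC | starting material
6 | diethyl (2S,3R)-3-[[3-bromo-4-(tert-butyldimethylsilyloxy)-5-methoxyphenyl]methyl]-2-hydroxybutanedioate | CCOC(=O)[C@@H](O)[C@@H](Cc1cc(OC)c(O[Si](C)(C)C(C)(C)C)c(Br)c1)C(=O)OCC | intermediate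
7 | (2S,3R)-3-[(3-bromo-4-hydroxy-5-methoxyphenyl)methyl]-2-hydroxybutanedioic acid | OC(=O)[C@@H](O)[C@@H](Cc1cc(OC)c(O)c(Br)c1)C(=O)O | intermediate
8 | (2R)-3-(3-bromo-4-hydroxy-5-methoxyphenyl)-2-[(2S,4S)-2-tert-butyl-5-oxo-1,3-dioxolan-4-yl]propanoic acid | CC(C)(C)[C@H]1O[C@@H]([C@@H](Cc2cc(OC)c(O)c(Br)c2)C(=O)O)C(=O)O1 | intermediate
9 | 3-benzyloxy-4-methoxybenzyl alcohol | COc1ccc(CO)cc1OCc1ccccc1 | starting material
10 | 3-benzyloxy-4-methoxybenzyl bromide | COc1ccc(CBr)cc1OCc1ccccc1 | intermediate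
11 | (2R)-2-[(2S,4S)-4-[(3-benzyloxy-4-methoxyphenyl)methyl]-2-tert-butyl-5-oxo-1,3-dioxolan-4-yl]-3-(3-bromo-4-hydroxy-5-methoxyphenyl)propanoic acid | CC(C)(C)[C@H]1O[C@@](Cc3ccc(OC)c(OCc4ccccc4)c3)([C@@H](Cc2cc(OC)c(O)c(Br)c2)C(=O)O)C(=O)O1 | intermediate
12 | (2S,3S)-2-[(3-benzyloxy-4-methoxyphenyl)methyl]-3-[(3-bromo-4-hydroxy-5-methoxyphenyl)methyl]butane-1,2,4-triol | COc1ccc(C[C@@](O)(CO)[C@H](CO)Cc3cc(OC)c(O)c(Br)c3)cc1OCc1ccccc1 | intermediate
13 | 4-benzyloxy-3-methoxybenzyl alcohol | COc1cc(CO)ccc1OCc1ccccc1 | starting material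
14 | 4-benzyloxy-3-methoxybenzyl bromide | COc1cc(CBr)ccc1OCc1ccccc1 | intermediate
15 | (2R)-2-[(2S,4S)-4-[(4-benzyloxy-3-methoxyphenyl)methyl]-2-tert-butyl-5-oxo-1,3-dioxolan-4-yl]-3-(3-bromo-4-hydroxy-5-methoxyphenyl)propanoic acid | CC(C)(C)[C@H]1O[C@@](Cc3ccc(OCc4ccccc4)c(OC)c3)([C@@H](Cc2cc(OC)c(O)c(Br)c2)C(=O)O)C(=O)O1 | intermediate
16 | (2S,3S)-2-[(4-benzyloxy-3-methoxyphenyl)methyl]-3-[(3-bromo-4-hydroxy-5-methoxyphenyl)methyl]butane-1,2,4-triol | COc1cc(C[C@@](O)(CO)[C@H](CO)Cc3cc(OC)c(O)c(Br)c3)ccc1OCc1ccccc1 | intermediate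
17 | 4-[(2S,3S)-3-[(4-benzyloxy-3-methoxyphenyl)methyl]-3,4-dihydroxy-2-(hydroxymethyl)butylidene]-2-bromo-6-methoxycyclohexa-2,5-dien-1-one (quinone methide, alkene geometry open) | COc1cc(C[C@@](O)(CO)[C@H](CO)C=C3C=C(OC)C(=O)C(Br)=C3)ccc1OCc1ccccc1 | intermediate
18 | (3S,4R,5S)-3-[(4-benzyloxy-3-methoxyphenyl)methyl]-5-(3-bromo-4-hydroxy-5-methoxyphenyl)-4-(hydroxymethyl)oxolan-3-ol | COc1cc(C[C@@]2(O)CO[C@H](c3cc(OC)c(O)c(Br)c3)[C@H]2CO)ccc1OCc1ccccc1 | intermediate
19 | (2S,3S,4S)-6-benzyloxy-4-(3-bromo-4-hydroxy-5-methoxyphenyl)-2,3-bis(hydroxymethyl)-7-methoxy-1,2,3,4-tetrahydronaphthalen-2-ol | Brc4cc([C@H]5c6cc(OCc7ccccc7)c(OC)cc6C[C@@](O)(CO)[C@@H]5CO)cc(OC)c4O | intermediate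
20 | (2S,3S,4S)-6-benzyloxy-4-(4-benzyloxy-3-bromo-5-methoxyphenyl)-2,3-bis(hydroxymethyl)-7-methoxy-1,2,3,4-tetrahydronaphthalen-2-ol | Brc4cc([C@H]5c6cc(OCc7ccccc7)c(OC)cc6C[C@@](O)(CO)[C@@H]5CO)cc(OC)c4OCc7ccccc7 | intermediate
21 | (2S,3S,4S)-6-benzyloxy-4-[4-benzyloxy-3-methoxy-5-(4,4,5,5-tetramethyl-1,3,2-dioxaborolan-2-yl)phenyl]-2,3-bis(hydroxymethyl)-7-methoxy-1,2,3,4-tetrahydronaphthalen-2-ol | CC1(C)OB(OC1(C)C)c4cc([C@H]5c6cc(OCc7ccccc7)c(OC)cc6C[C@@](O)(CO)[C@@H]5CO)cc(OC)c4OCc7ccccc7 | intermediate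
22 | (2S,3S)-2-[(3-benzyloxy-4-methoxyphenyl)methyl]-3-[[2'-benzyloxy-5'-[(1S,2S,3S)-7-benzyloxy-3-hydroxy-2,3-bis(hydroxymethyl)-6-methoxy-1,2,3,4-tetrahydronaphthalen-1-yl]-6-hydroxy-3',5-dimethoxybiphenyl-3-yl]methyl]butane-1,2,4-triol (seco-triol precursor) | COc1ccc(C[C@@](O)(CO)[C@H](CO)Cc3cc(OC)c(O)c(-c4cc([C@H]5c6cc(OCc9ccccc9)c(OC)cc6C[C@@](O)(CO)[C@@H]5CO)cc(OC)c4OCc9ccccc9)c3)cc1OCc1ccccc1 | intermediate
23 | ring B p-quinone methide of 22 (4-alkylidene-2-aryl-6-methoxycyclohexa-2,5-dien-1-one, alkene geometry open) | COc1ccc(C[C@@](O)(CO)[C@H](CO)C=C3C=C(OC)C(=O)C(c4cc([C@H]5c6cc(OCc9ccccc9)c(OC)cc6C[C@@](O)(CO)[C@@H]5CO)cc(OC)c4OCc9ccccc9)=C3)cc1OCc1ccccc1 | intermediate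
24 | (3S,4R,5S)-3-[(3-benzyloxy-4-methoxyphenyl)methyl]-5-[2'-benzyloxy-5'-[(1S,2S,3S)-7-benzyloxy-3-hydroxy-2,3-bis(hydroxymethyl)-6-methoxy-1,2,3,4-tetrahydronaphthalen-1-yl]-6-hydroxy-3',5-dimethoxybiphenyl-3-yl]-4-(hydroxymethyl)oxolan-3-ol (tribenzyl ether of the target) | COc1ccc(C[C@@]2(O)CO[C@H](c3cc(OC)c(O)c(-c4cc([C@H]5c6cc(OCc9ccccc9)c(OC)cc6C[C@@](O)(CO)[C@@H]5CO)cc(OC)c4OCc9ccccc9)c3)[C@H]2CO)cc1OCc1ccccc1 | intermediate
25 | (3S,4R,5S)-5-[2',6-dihydroxy-5'-[(1S,2S,3S)-3,7-dihydroxy-2,3-bis(hydroxymethyl)-6-methoxy-1,2,3,4-tetrahydronaphthalen-1-yl]-3',5-dimethoxybiphenyl-3-yl]-3-[(3-hydroxy-4-methoxyphenyl)methyl]-4-(hydroxymethyl)oxolan-3-ol (CNP0252244.1) | COc1ccc(C[C@@]2(O)CO[C@H](c3cc(OC)c(O)c(-c4cc([C@H]5c6cc(O)c(OC)cc6C[C@@](O)(CO)[C@@H]5CO)cc(OC)c4O)c3)[C@H]2CO)cc1O | target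

**Count**

Total steps: 18. Longest linear sequence: 14 steps (steps 1–6 and 11–18).

**Steps most likely to fail**

1. Step 17 (proposed new method). The oxidase may fail to admit the bulky biaryl phenol, or the quinone methide may be hydrated or tautomerised to a styrene before the hydroxyl closes the ring, leaving low conversion or open-chain by-products. The fallback sets out from 22 and comes back at 24. One equivalent of DDQ in CH2Cl2/1,4-dioxane at 0 °C should take the only phenol of 22 to the same quinone methide 23 in solution, where the C5 hydroxyl closes the oxolane under control by C3. This is the chemical quinone-methide etherification already run on 16 in step 13, and it makes no compound outside the list (F0).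

2. Step 11 (step 8 is the same operation). Enolisation of the trilithio species may be incomplete through aggregation, or the phenoxide or carboxylate may be O-benzylated, lowering the yield of C-alkylation. The fallback sets out from 8 and comes back at 16 and removes the phenoxide from the alkylation. TBSCl and imidazole in DMF should silylate both acidic groups to give the bis-silyl derivative, tert-butyldimethylsilyl (2R)-3-[3-bromo-4-(tert-butyldimethylsilyloxy)-5-methoxyphenyl]-2-[(2S,4S)-2-tert-butyl-5-oxo-1,3-dioxolan-4-yl]propanoate F1. Aqueous acetic acid in THF cleaves only the silyl ester to the silyl ether acid, (2R)-3-[3-bromo-4-(tert-butyldimethylsilyloxy)-5-methoxyphenyl]-2-[(2S,4S)-2-tert-butyl-5-oxo-1,3-dioxolan-4-yl]propanoic acid F2. Its dianion (LiHMDS, 2.2 equiv, THF, −78 °C) is alkylated with 14, anti to the tert-butyl group, to the silyl ether of 15, F3. LiAlH4 in THF then gives the silyl ether of 16, F4, and Bu4NF in THF frees the phenol to give 16.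

3. Step 13. DDQ may over-oxidise the product phenol, or the acid stage may stall at oxolane 18 or erode a benzyl ether, giving mixtures instead of the tetralin. The fallback sets out from 15 and comes back at 19 and closes the carbocycle before any hydroxyl is unmasked. DDQ in CH2Cl2 with TFA at 0 °C should oxidise the phenol of 15 to the quinone methide acid, (2R)-2-[(2S,4S)-4-[(4-benzyloxy-3-methoxyphenyl)methyl]-2-tert-butyl-5-oxo-1,3-dioxolan-4-yl]-3-(3-bromo-5-methoxy-4-oxocyclohexa-2,5-dien-1-ylidene)propanoic acid F5. With no oxygen nucleophile in reach of a five-membered ring, Friedel–Crafts attack by ring D should give the spiro tetralin acid, (2S,4S,1'S,2'R)-7'-benzyloxy-1'-(3-bromo-4-hydroxy-5-methoxyphenyl)-2-tert-butyl-6'-methoxy-5-oxo-1',4'-dihydro-2'H-spiro[1,3-dioxolane-4,3'-naphthalene]-2'-carboxylic acid F6, with the aryl group trans to the carboxyl. LiAlH4 in THF at 0 °C to rt then reduces the dioxolanone and the acid to give 19.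

**Further compounds**

F0 | step 17 | none | none
F1 | step 11 | tert-butyldimethylsilyl (2R)-3-[3-bromo-4-(tert-butyldimethylsilyloxy)-5-methoxyphenyl]-2-[(2S,4S)-2-tert-butyl-5-oxo-1,3-dioxolan-4-yl]propanoate | CC(C)(C)[C@H]1O[C@@H]([C@@H](Cc2cc(OC)c(O[Si](C)(C)C(C)(C)C)c(Br)c2)C(=O)O[Si](C)(C)C(C)(C)C)C(=O)O1
F2 | step 11 | (2R)-3-[3-bromo-4-(tert-butyldimethylsilyloxy)-5-methoxyphenyl]-2-[(2S,4S)-2-tert-butyl-5-oxo-1,3-dioxolan-4-yl]propanoic acid | CC(C)(C)[C@H]1O[C@@H]([C@@H](Cc2cc(OC)c(O[Si](C)(C)C(C)(C)C)c(Br)c2)C(=O)O)C(=O)O1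
F3 | step 11 | (2R)-2-[(2S,4S)-4-[(4-benzyloxy-3-methoxyphenyl)methyl]-2-tert-butyl-5-oxo-1,3-dioxolan-4-yl]-3-[3-bromo-4-(tert-butyldimethylsilyloxy)-5-methoxyphenyl]propanoic acid | CC(C)(C)[C@H]1O[C@@](Cc3ccc(OCc4ccccc4)c(OC)c3)([C@@H](Cc2cc(OC)c(O[Si](C)(C)C(C)(C)C)c(Br)c2)C(=O)O)C(=O)O1
F4 | step 11 | (2S,3S)-2-[(4-benzyloxy-3-methoxyphenyl)methyl]-3-[[3-bromo-4-(tert-butyldimethylsilyloxy)-5-methoxyphenyl]methyl]butane-1,2,4-triol | COc1cc(C[C@@](O)(CO)[C@H](CO)Cc3cc(OC)c(O[Si](C)(C)C(C)(C)C)c(Br)c3)ccc1OCc1ccccc1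
F5 | step 13 | (2R)-2-[(2S,4S)-4-[(4-benzyloxy-3-methoxyphenyl)methyl]-2-tert-butyl-5-oxo-1,3-dioxolan-4-yl]-3-(3-bromo-5-methoxy-4-oxocyclohexa-2,5-dien-1-ylidene)propanoic acid | CC(C)(C)[C@H]1O[C@@](Cc3ccc(OCc4ccccc4)c(OC)c3)([C@@H](C=C2C=C(OC)C(=O)C(Br)=C2)C(=O)O)C(=O)O1
F6 | step 13 | (2S,4S,1'S,2'R)-7'-benzyloxy-1'-(3-bromo-4-hydroxy-5-methoxyphenyl)-2-tert-butyl-6'-methoxy-5-oxo-1',4'-dihydro-2'H-spiro[1,3-dioxolane-4,3'-naphthalene]-2'-carboxylic acid | CC(C)(C)[C@H]1O[C@]2(Cc3cc(OC)c(OCc4ccccc4)cc3[C@H](c3cc(OC)c(O)c(Br)c3)[C@H]2C(=O)O)C(=O)O1
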